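Remark: the target has no stereocentre and no stereogenic double bond, so no SMILES below carries a stereodescriptor; compounds 1, 2 and 7 are taken as catalogue chemicals.

## Analysis of the target

Malabaricone C (11) is an achiral diarylnonanoid. Its nonan-1-one chain C1–C9 carries ring A, a 2,6-dihydroxyphenyl ring (C1′–C6′, hydroxyls on C2′ and C6′), on the carbonyl carbon C1, and ring B, a 3,4-dihydroxyphenyl ring (C1″–C6″), on the terminal methylene C9. With no stereocentres, the problem is one of regiochemistry and oxidation level. The hard bond is C1–C1′, because C1′ lies between the two oxygen-bearing carbons C2′ and C6′. Electrophilic acylation of a 1,3-dioxygenated benzene goes para to one oxygen instead, and a metallated C1′ is hindered by two ortho substituents. The feature that invites the chosen move is that C1, C1′, C2′–O and C6′–O together form the enol of a cyclic β-triketone, so ring A plus C1 is a 2-acylcyclohexane-1,3-dione one dehydrogenation away from the arene. In that mirror-symmetric dione the future C1′ is the only carbon between two carbonyls. A second feature is that C1–C9 is the skeleton of a nine-carbon α,ω-diacid, and C9 sits para to an oxygen of ring B, exactly where a 1,2-dioxygenated benzene is acylated naturally. The sensitive groups are the free catechol of ring B (air oxidation to the ortho-quinone, especially in base), both electron-rich rings towards electrophilic halogen and oxidants, and the chelated aryl ketone. Ring B is therefore carried as its dimethyl ether, and all phenols are freed in the last step.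

## Retrosynthetic reasoning

**11 from 10.** The last disconnection cuts three O–CH3 bonds: two on ring B and one on C6′–O of ring A. It is placed last because the free catechol is the most fragile part of the molecule. The forward step needs one Lewis-acid ether cleavage that removes two unactivated methyl groups and one carbonyl-chelated methyl group without touching the ketone or the chain.

**10 from 9.** No carbon–carbon bond is cut here; ring A is taken back to its saturated form. In 9 the carbons C3′, C4′ and C5′ are methylenes and C2′/C6′ are the carbonyl and enol carbons of a β-triketone. What is gained is a non-aromatic, strongly acidic ring whose acyl group can only sit on C1′. The forward step has to remove two hydrogens from the ring in a medium that caps one ring A oxygen as the methyl ether seen in 10, leaving the ring B ethers and the benzylic C9 alone.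

**9 from 6 and 7 (key disconnection).** The C1–C1′ bond is cut between the carbonyl carbon of acid 6 and C2 of dione 7. This is the most simplifying cut: it splits the molecule into a C15 fragment holding the whole chain and ring B, and a C6 fragment holding every carbon of ring A. Because 7 is symmetric, the regiochemistry that defeats acylation of an aromatic ring A does not arise. The forward reaction has to O-acylate the enol of 7 to give 8 and then move the acyl group from oxygen to carbon, driven by formation of the acidic triketone 9.

**6 from 5 from 4.** These are functional-group changes only. The acid of 6 is unmasked from the methyl ester of 5, and the benzylic methylene C9 of 5 comes from the aryl ketone of 4. That ketone is kept in the plan because it is the handle by which ring B is attached.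

**4 from 1 and 2 (through 3).** The C9–C1″ bond is cut as a Friedel–Crafts acylation of 2 para to one methoxy group. Here the innate selectivity of electrophilic substitution is the one the target needs. Compound 1 supplies all nine chain carbons with the two ends already differentiated, so the chain is never built bond by bond; its free acid end is activated as 3.

## Alternatives that were turned down

Alternative 1: the textbook route keeps ring A aromatic and makes C1′ the nucleophile. 1,3-Dimethoxybenzene A1 would be lithiated between its two methoxy groups and added to N-methoxy-N-methyl-9-(3,4-dimethoxyphenyl)nonanamide A2, made from 6. This gives 1-(2,6-dimethoxyphenyl)-9-(3,4-dimethoxyphenyl)nonan-1-one A3, and a four-fold ether cleavage then gives 11. It would probably work, but it is no shorter from 6 (three steps against three). The carbanion at C1′ is basic and flanked by two ortho substituents, so addition to an enolisable amide competes with α-deprotonation and needs cryogenic conditions. In A3 the carbonyl is twisted out of the ring plane, and four ethers must be cleaved at the end. It also uses neither the symmetry nor the triketone character of ring A, and it is the route drawn first.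

Alternative 2: ring A could be made from another ring. 4-Hydroxy-2H-pyran-2-one A4 would be C-acylated with 6 to give 3-[9-(3,4-dimethoxyphenyl)nonanoyl]-4-hydroxy-2H-pyran-2-one A5 and O-methylated to the 4-methoxy compound A6. An inverse-demand Diels–Alder reaction of A6 with 1,1-dimethoxyethene A7 would form C1′–C2′ and C3′–C4′; decarboxylative cycloreversion and β-elimination of one methoxy group would then give A3. It was turned down for three reasons. The 6-unsubstituted pyranone A4 is not a commodity. The 4-methoxy group of A6 donates into the diene and should make the cycloaddition sluggish, and methylation of A5 is ambident. Finally, three steps would be spent assembling six ring carbons that 7 supplies in one piece, and the route still ends at A3 with four ethers.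

Alternative 3: an electrochemical cut in the chain at C7–C8. A mixed Kolbe electrolysis of 3-(3,4-dimethoxyphenyl)propanoic acid A8 with 8-(2,6-dimethoxyphenyl)-8-oxooctanoic acid A9 would couple the two alkyl radicals formed by anodic decarboxylation and give A3. It was turned down because the anode potential needed for carboxylate oxidation lies above that at which dimethoxyarenes are oxidised, so ring oxidation and intramolecular trapping by the carboxylate of A8 would compete. Statistical homo-coupling of each radical also wastes both acids. Moreover, A9 still contains the hindered ring A ketone, so the real problem is only moved, and the bond formed is a plain CH2–CH2 bond that 1 already contains.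

Key step: step 4

## Route

Step 1
Reactants: 1 monomethyl azelate (9-methoxy-9-oxononanoic acid); 2 veratrole (1,2-dimethoxybenzene)
Product: 4 methyl 9-(3,4-dimethoxyphenyl)-9-oxononanoate, via methyl 9-chloro-9-oxononanoate 3 (not isolated)
Conditions: (COCl)2, DMF (cat.), CH2Cl2, 0 °C → rt, evaporate; then 2, AlCl3 (2.2 equiv), CH2Cl2, 0 °C → rt; aq. HCl
Reagents that add atoms: none
Why: Friedel–Crafts acylation of veratrole by the acid chloride 3 should go para to one methoxy group (the position ortho to both is hindered), which is exactly the 3,4-dioxygenated pattern of ring B; the methyl ester is only complexed by AlCl3 at this temperature and should survive.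

Step 2
Reactants: 4 methyl 9-(3,4-dimethoxyphenyl)-9-oxononanoate
Product: 5 methyl 9-(3,4-dimethoxyphenyl)nonanoate
Conditions: H2 (4 bar), 10% Pd/C, AcOH, HClO4 (cat.), 50 °C
Reagents that add atoms: none
Why: Catalytic hydrogenolysis of an aryl ketone: reduction to the benzylic alcohol and acid-assisted hydrogenolysis of the C9–O bond, made easy by the para-methoxy group; ester, ethers and arene should be untouched under these conditions.

Step 3
Reactants: 5 methyl 9-(3,4-dimethoxyphenyl)nonanoate
Product: 6 9-(3,4-dimethoxyphenyl)nonanoic acid
Conditions: LiOH·H2O, THF/MeOH/H2O, rt; then 1 M HCl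
Reagents that add atoms: lithium hydroxide, [Li+].[OH-]
Why: Plain saponification of an unhindered methyl ester by acyl–oxygen cleavage; nothing else in 5 is base-sensitive.

Step 4
Reactants: 6 9-(3,4-dimethoxyphenyl)nonanoic acid; 7 cyclohexane-1,3-dione
Product: 9 2-[9-(3,4-dimethoxyphenyl)nonanoyl]-3-hydroxycyclohex-2-en-1-one, via enol ester 8 (not isolated)
Conditions: DCC (1.2 equiv), DMAP (0.3 equiv), Et3N (1.5 equiv), CH2Cl2, 0 °C → rt; filter; 1 M HCl wash
Reagents that add atoms: none
Why: Carbodiimide activation of 6 and DMAP-catalysed acyl transfer should first give the kinetic O-acyl product 8 (a Steglich-type esterification of the enol of 7). DMAP then re-enters at the activated ester carbonyl of 8 and hands the acyl group to the soft carbon C2 of the dione enolate, a 1,3 O→C acyl shift that is the standard way to make 2-acylcyclohexane-1,3-diones from their enol esters under aminopyridine or cyanide catalysis. The step closes no ring and creates no stereocentre. It forms the C1–C1′ bond of the target and so joins the C15 chain–ring B fragment to all six carbons of ring A in one operation. The selectivity needed is C- over O-acylation and C2 over C4/C6. O-acylation is reversible under acyl-transfer catalysis, whereas acylation at C2 gives a β-triketone that Et3N deprotonates at once to a doubly stabilised enolate, a thermodynamic sink that acylation at C4 or C6 cannot reach. Because 7 is mirror-symmetric, C2 is its only carbon between two carbonyls, so the acyl group must end on the future C1′ between the two future phenol oxygens. The dimethoxyphenyl ring of 6 is a spectator, the urea is filtered off, and the acid wash returns the neutral enol 9.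

Step 5
Reactants: 9 2-[9-(3,4-dimethoxyphenyl)nonanoyl]-3-hydroxycyclohex-2-en-1-one
Product: 10 9-(3,4-dimethoxyphenyl)-1-(2-hydroxy-6-methoxyphenyl)nonan-1-one
Conditions: I2 (2 equiv), MeOH, reflux; aq. Na2S2O3
Reagents that add atoms: methanol, CO
Why: Iodine–methanol oxidative aromatisation, a known reaction of cyclohexenones and 2-acylcyclohexane-1,3-diones: acid-catalysed formation of the vinylogous methyl ester, α-iodination of the remaining ring ketone, loss of HI and tautomerisation to the phenol, whose chelated hydroxyl is not etherified. Iodination on the chain α-carbon is reversible in the presence of HI, while ring iodination is drained by irreversible aromatisation.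

Step 6
Reactants: 10 9-(3,4-dimethoxyphenyl)-1-(2-hydroxy-6-methoxyphenyl)nonan-1-one
Product: 11 malabaricone C, 1-(2,6-dihydroxyphenyl)-9-(3,4-dihydroxyphenyl)nonan-1-one
Conditions: BBr3 (6 equiv), CH2Cl2, −78 °C → rt; H2O, 0 °C
Reagents that add atoms: none
Why: Lewis-acid cleavage of aryl methyl ethers by BBr3; the ether ortho to the carbonyl is cleaved with chelation assistance and the two ring B ethers by the usual bromide attack on the boron-complexed methyl group, and the ketone and chain should be inert.

## Compound list

1 | monomethyl azelate (9-methoxy-9-oxononanoic acid) | COC(=O)CCCCCCCC(=O)O | starting material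
2 | veratrole (1,2-dimethoxybenzene) | COc1ccccc1OC | starting material
3 | methyl 9-chloro-9-oxononanoate | COC(=O)CCCCCCCC(=O)Cl | intermediate
4 | methyl 9-(3,4-dimethoxyphenyl)-9-oxononanoate | COC(=O)CCCCCCCC(=O)c1ccc(OC)c(OC)c1 | intermediate
5 | methyl 9-(3,4-dimethoxyphenyl)nonanoate | COC(=O)CCCCCCCCc1ccc(OC)c(OC)c1 | intermediate
6 | 9-(3,4-dimethoxyphenyl)nonanoic acid | OC(=O)CCCCCCCCc1ccc(OC)c(OC)c1 | intermediate
7 | cyclohexane-1,3-dione | O=C1CCCC(=O)C1 | starting material
8 | 3-oxocyclohex-1-en-1-yl 9-(3,4-dimethoxyphenyl)nonanoate | O=C1CCCC(OC(=O)CCCCCCCCc2ccc(OC)c(OC)c2)=C1 | intermediate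
9 | 2-[9-(3,4-dimethoxyphenyl)nonanoyl]-3-hydroxycyclohex-2-en-1-one (enol form of the 2-acylcyclohexane-1,3-dione) | O=C1CCCC(O)=C1C(=O)CCCCCCCCc1ccc(OC)c(OC)c1 | intermediate
10 | 9-(3,4-dimethoxyphenyl)-1-(2-hydroxy-6-methoxyphenyl)nonan-1-one | COc1cccc(O)c1C(=O)CCCCCCCCc1ccc(OC)c(OC)c1 | intermediate
11 | malabaricone C, 1-(2,6-dihydroxyphenyl)-9-(3,4-dihydroxyphenyl)nonan-1-one | O=C(CCCCCCCCc1ccc(O)c(O)c1)c1c(O)cccc1O | target

## Step count and risk

Total step count: 6. Longest linear sequence: 6 steps (1 and 2 to 11); 7 enters in step 4.

**Step 4 (key step).** The acyl group may stop on oxygen if the O→C migration of 8 is slow. The activated acid may also rearrange to an unreactive N-acylurea, or the triketone may be deacylated by retro-Claisen cleavage during work-up. The fallback gives up the saturated ring A; it sets out from 5 and comes back at 10. Partial reduction of 5 (i-Bu2AlH, toluene, −78 °C) would give 9-(3,4-dimethoxyphenyl)nonanal F1. 3-Methoxyphenol would be protected (MOMCl, i-Pr2NEt) as 1-methoxy-3-(methoxymethoxy)benzene F2. n-BuLi in THF at 0 °C should deprotonate F2 between its two oxygens to give [2-methoxy-6-(methoxymethoxy)phenyl]lithium F3. Addition of F3 to F1 would give racemic 9-(3,4-dimethoxyphenyl)-1-[2-methoxy-6-(methoxymethoxy)phenyl]nonan-1-ol F4. Dess–Martin oxidation would give 9-(3,4-dimethoxyphenyl)-1-[2-methoxy-6-(methoxymethoxy)phenyl]nonan-1-one F5, and HCl in MeOH would remove the acetal to give 10.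

**Step 5.** Acid-catalysed methanolysis of the triketone (loss of the side chain) may compete with aromatisation. Dehydrogenation may also be incomplete, the second ring A oxygen may be methylated as well, or the newly formed activated phenol ring may be iodinated. The fallback replaces the ionic halogenation–elimination by a metal-catalysed dehydrogenation; it sets out from 9 and comes back at 11. Heating 9 with 10% Pd/C in refluxing diglyme under a nitrogen sweep should give 1-(2,6-dihydroxyphenyl)-9-(3,4-dimethoxyphenyl)nonan-1-one F6. The conditions of step 6, which then have only the two ring B ethers to cleave, would convert F6 into 11.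

**Step 1.** AlCl3 may remove the methyl group of the ether para to the new ketone if the reaction is run too long or too warm, and complexation of the ester may slow the acylation. The fallback reverses the polarity of ring B; it sets out from 2 and comes back at 4. Bromination of 2 (NBS, MeCN) would give 4-bromo-1,2-dimethoxybenzene F7, and magnesium in THF would give (3,4-dimethoxyphenyl)magnesium bromide F8. Acylation of F8 with 3, made from 1 as in step 1, under Fe(acac)3 catalysis in THF at −78 °C should give 4 with the ester intact.

**Step 6.** Cleavage of the three ethers may stop part-way and leave partially methylated phenols that are hard to separate, and the freed catechol may be oxidised during work-up. The fallback moves the two hard cleavages to an earlier, more robust stage; it sets out from 9 and comes back at 11. BBr3 on 9 would give 2-[9-(3,4-dihydroxyphenyl)nonanoyl]-3-hydroxycyclohex-2-en-1-one F9. The conditions of step 5 would turn F9 into 9-(3,4-dihydroxyphenyl)-1-(2-hydroxy-6-methoxyphenyl)nonan-1-one F10; the catechol should tolerate iodine in the acidic, reducing medium. The single remaining, carbonyl-chelated ether of F10 would then be cleaved by BCl3 in CH2Cl2 at −78 → 0 °C to give 11.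

## Further compounds

F1 | step 4 | 9-(3,4-dimethoxyphenyl)nonanal | O=CCCCCCCCCc1ccc(OC)c(OC)c1
F2 | step 4 | 1-methoxy-3-(methoxymethoxy)benzene | COCOc1cccc(OC)c1
F3 | step 4 | [2-methoxy-6-(methoxymethoxy)phenyl]lithium | [Li]c1c(OC)cccc1OCOC
F4 | step 4 | 9-(3,4-dimethoxyphenyl)-1-[2-methoxy-6-(methoxymethoxy)phenyl]nonan-1-ol (racemic) | COCOc1cccc(OC)c1C(O)CCCCCCCCc1ccc(OC)c(OC)c1
F5 | step 4 | 9-(3,4-dimethoxyphenyl)-1-[2-methoxy-6-(methoxymethoxy)phenyl]nonan-1-one | COCOc1cccc(OC)c1C(=O)CCCCCCCCc1ccc(OC)c(OC)c1
F6 | step 5 | 1-(2,6-dihydroxyphenyl)-9-(3,4-dimethoxyphenyl)nonan-1-one | COc1ccc(CCCCCCCCC(=O)c2c(O)cccc2O)cc1OC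
F7 | step 1 | 4-bromo-1,2-dimethoxybenzene | COc1ccc(Br)cc1OC
F8 | step 1 | (3,4-dimethoxyphenyl)magnesium bromide | COc1ccc([Mg]Br)cc1OC
F9 | step 6 | 2-[9-(3,4-dihydroxyphenyl)nonanoyl]-3-hydroxycyclohex-2-en-1-one | O=C1CCCC(O)=C1C(=O)CCCCCCCCc1ccc(O)c(O)c1
F10 | step 6 | 9-(3,4-dihydroxyphenyl)-1-(2-hydroxy-6-methoxyphenyl)nonan-1-one | COc1cccc(O)c1C(=O)CCCCCCCCc1ccc(O)c(O)c1
A1 | alternative 1 | 1,3-dimethoxybenzene | COc1cccc(OC)c1
A2 | alternative 1 | N-methoxy-N-methyl-9-(3,4-dimethoxyphenyl)nonanamide | CON(C)C(=O)CCCCCCCCc1ccc(OC)c(OC)c1
A3 | alternative 1 | 1-(2,6-dimethoxyphenyl)-9-(3,4-dimethoxyphenyl)nonan-1-one | COc1cccc(OC)c1C(=O)CCCCCCCCc1ccc(OC)c(OC)c1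
A4 | alternative 2 | 4-hydroxy-2H-pyran-2-one | O=C1C=C(O)C=CO1
A5 | alternative 2 | 3-[9-(3,4-dimethoxyphenyl)nonanoyl]-4-hydroxy-2H-pyran-2-one | O=C1OC=CC(O)=C1C(=O)CCCCCCCCc1ccc(OC)c(OC)c1
A6 | alternative 2 | 3-[9-(3,4-dimethoxyphenyl)nonanoyl]-4-methoxy-2H-pyran-2-one | COC1=C(C(=O)CCCCCCCCc2ccc(OC)c(OC)c2)C(=O)OC=C1
A7 | alternative 2 | 1,1-dimethoxyethene | C=C(OC)OC
A8 | alternative 3 | 3-(3,4-dimethoxyphenyl)propanoic acid | COc1ccc(CCC(=O)O)cc1OC
A9 | alternative 3 | 8-(2,6-dimethoxyphenyl)-8-oxooctanoic acid | COc1cccc(OC)c1C(=O)CCCCCCC(=O)O
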